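## Retrosynthetic overview

- The target is reached by hydrogenation/debenzylation of a cross-metathesis product, made from an allyl-bearing hydroxy-lactone and 1-(benzyloxy)-4-(oct-7-en-1-yl)benzene.
- The γ-lactone and its secondary OH come from anti-hydroxylactonisation (epoxide opening with inversion) of a (Z)-β,γ-unsaturated 6-hydroxy acid. The Z geometry is inherited from a ring.
- That hydroxy acid comes from a seven-membered lactone, made by Baeyer–Villiger oxidation of an α-methyl-α-allyl cyclohexenone. The quaternary carbon becomes the tertiary carbinol with retention.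
- The cyclohexenone comes from enantioselective allylation of a silyl dienol ether, itself made by Birch reduction of silylated 2,4-dimethylphenol. All six backbone carbons C1–C6 and both C-methyl groups of the lactone/carbinol part come from the xylenol ring.
- Ring order: arene → cyclohexa-1,4-diene → cyclohexenone → oxepinone (ring expansion) → ring-opened acid → γ-lactone (the only ring of the target, closed in step 5).

Assumption: ligands, catalysts and oxidants are bought, and the olefin of 14, formed as an E/Z mixture, is drawn as E because it is hydrogenated in the next step.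

## Route

**Step 1**
Reactants: 1 2,4-dimethylphenol
Product: 2 tert-butyl(2,4-dimethylphenoxy)dimethylsilane
Conditions: TBSCl (1.1 equiv), imidazole (2 equiv), DMF, 25 °C
Reagents that add atoms: tert-butyldimethylsilyl chloride (TBSCl), CC(C)(C)[Si](C)(C)Cl
Why: Standard imidazole-promoted O-silylation of a phenol, which gives an aryl silyl ether that survives dissolving-metal reduction and later serves as a latent enolate.

**Step 2**
Reactants: 2 tert-butyl(2,4-dimethylphenoxy)dimethylsilane
Product: 3 tert-butyl[(2,4-dimethylcyclohexa-1,4-dien-1-yl)oxy]dimethylsilane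
Conditions: Li (4 equiv), NH3(l)/THF, t-BuOH (3 equiv), −78 → −33 °C; then MeOH, pentane extraction
Reagents that add atoms: none
Why: Birch reduction, in which the silyloxy donor directs protonation to C3 and C6 so that the oxygen and both methyl groups stay on sp2 carbons, giving a tetrasubstituted silyl enol ether (a regiodefined enolate at the methyl-bearing carbon) and a ring-locked cis trisubstituted olefin; no stereocentre is formed.

**Step 3**
Reactants: 3 tert-butyl[(2,4-dimethylcyclohexa-1,4-dien-1-yl)oxy]dimethylsilane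
Product: 4 (6R)-4,6-dimethyl-6-(prop-2-en-1-yl)cyclohex-3-en-1-one
Conditions: diallyl carbonate (1.05 equiv), Pd2(dba)3 (2.5 mol%), (S)-t-Bu-PHOX (6.25 mol%), Bu4N[Ph3SiF2] (TBAT, 35 mol%), THF, 25 °C
Reagents that add atoms: diallyl carbonate, C=CCOC(=O)OCC=C
Why: Enantioselective Tsuji allylation of a fluoride/alkoxide-unmasked tetrasubstituted enolate with a zerovalent palladium–phosphinooxazoline catalyst, where the (S)-ligand delivers allyl to the same enolate face as in its known formation of (S)-2-allyl-2-methylcyclohexanone (about 85–90% ee expected), which here is the 6R quaternary centre because the ring CH2 next to the olefin outranks allyl.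

**Step 4**
Reactants: 4 (6R)-4,6-dimethyl-6-(prop-2-en-1-yl)cyclohex-3-en-1-one
Product: 5 (7R)-5,7-dimethyl-7-(prop-2-en-1-yl)-6,7-dihydrooxepin-2(3H)-one
Conditions: (Me3SiO)2 (1.5 equiv), Me3SiOTf (10 mol%), CH2Cl2, −78 → −40 °C; then pyridine, aq. NaHCO3
Reagents that add atoms: bis(trimethylsilyl) peroxide, C[Si](C)(C)OO[Si](C)(C)C
Why: Baeyer–Villiger oxidation with a nucleophilic silyl peroxide that does not epoxidise olefins, in which the fully substituted α-carbon migrates in preference to the allylic CH2 and does so with retention, turning the C–C quaternary centre into the tertiary C–O centre (7R).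

**Step 5**
Reactants: 5 (7R)-5,7-dimethyl-7-(prop-2-en-1-yl)-6,7-dihydrooxepin-2(3H)-one
Product: 9 (4S,5S)-4-hydroxy-5-[(2R)-2-hydroxy-2-methylpent-4-en-1-yl]-5-methyloxolan-2-one, via lithium hydroxy-dienoate 6 (not isolated), via lithium epoxy-carboxylate 7 (not isolated), via epoxy acid 8 (not isolated)
Conditions: LiOH (1.2 equiv), THF/H2O, 0 → 25 °C; then L-fructose-derived Shi ketone (30 mol%), Oxone (2KHSO5·KHSO4·K2SO4, 1.4 equiv KHSO5), K2CO3, Bu4NHSO4 (cat.), MeCN/(MeO)2CH2/aq. Na2B4O7 buffer (pH 10.5), 0 °C; then aq. HCl to pH 2, EtOAc, 25 °C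
Reagents that add atoms: lithium hydroxide, [Li+].[OH-]; potassium peroxymonosulfate (active component of Oxone), [K+].[O-]S(=O)(=O)OO
Why: Saponification at the acyl carbon leaves the tertiary C–O centre untouched, Shi epoxidation then oxidises only the electron-rich trisubstituted (Z)-olefin on the face fixed by the spiro transition state of the L-fructose-derived dioxirane to give the (2S,3R)-oxirane, and on acidification the carboxylic acid opens the protonated epoxide at its tertiary carbon with inversion (epoxide-opening lactonisation), which sets C5 as S and leaves the epoxide oxygen as the 4S hydroxyl cis to the side-chain CH2.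

**Step 6**
Reactants: 10 1-(benzyloxy)-4-bromobenzene; 11 8-bromooct-1-ene
Product: 13 1-(benzyloxy)-4-(oct-7-en-1-yl)benzene, via aryl Grignard reagent 12 (not isolated)
Conditions: Mg, THF, 65 °C; then 11 (0.9 equiv), Li2CuCl4 (3 mol%), THF, 0 → 25 °C
Reagents that add atoms: none
Why: Copper-catalysed (Kochi-type) cross-coupling of an aryl Grignard reagent with a primary alkyl bromide, which tolerates the terminal olefin and the benzyl ether.

**Step 7**
Reactants: 9 (4S,5S)-4-hydroxy-5-[(2R)-2-hydroxy-2-methylpent-4-en-1-yl]-5-methyloxolan-2-one; 13 1-(benzyloxy)-4-(oct-7-en-1-yl)benzene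
Product: 14 (4S,5S)-5-[(2R,4E)-11-[4-(benzyloxy)phenyl]-2-hydroxy-2-methylundec-4-en-1-yl]-4-hydroxy-5-methyloxolan-2-one
Conditions: 13 (3 equiv), second-generation Grubbs catalyst RuCl2(=CHPh)(H2IMes)(PCy3) (5 mol%), CH2Cl2, 40 °C
Reagents that add atoms: none
Why: Olefin cross-metathesis between two terminal olefins, driven by loss of ethylene and by excess of the unhindered partner, which tolerates free hydroxyls and the lactone and touches no stereocentre.

**Step 8**
Reactants: 14 (4S,5S)-5-[(2R,4E)-11-[4-(benzyloxy)phenyl]-2-hydroxy-2-methylundec-4-en-1-yl]-4-hydroxy-5-methyloxolan-2-one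
Product: 15 (4S,5S)-4-hydroxy-5-[(2R)-2-hydroxy-11-(4-hydroxyphenyl)-2-methylundecyl]-5-methyloxolan-2-one
Conditions: H2 (1 atm), 10% Pd/C, EtOAc, 25 °C
Reagents that add atoms: none
Why: Heterogeneous catalytic hydrogenation saturates the disubstituted olefin and hydrogenolyses the benzyl aryl ether in one operation under neutral conditions that leave the β-hydroxy lactone and the tertiary alcohol intact.

## Compound list

1 | 2,4-dimethylphenol | Cc1ccc(O)c(C)c1 | starting material
2 | tert-butyl(2,4-dimethylphenoxy)dimethylsilane | Cc1ccc(O[Si](C)(C)C(C)(C)C)c(C)c1 | intermediate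
3 | tert-butyl[(2,4-dimethylcyclohexa-1,4-dien-1-yl)oxy]dimethylsilane | CC1=CCC(O[Si](C)(C)C(C)(C)C)=C(C)C1 | intermediate
4 | (6R)-4,6-dimethyl-6-(prop-2-en-1-yl)cyclohex-3-en-1-one | O=C1CC=C(C)C[C@@]1(C)CC=C | intermediate
5 | (7R)-5,7-dimethyl-7-(prop-2-en-1-yl)-6,7-dihydrooxepin-2(3H)-one | O=C1CC=C(C)C[C@@](C)(CC=C)O1 | intermediate
6 | lithium (3Z,6R)-6-hydroxy-4,6-dimethylnona-3,8-dienoate | [Li+].[O-]C(=O)C/C=C(C)\C[C@](C)(O)CC=C | intermediate (not isolated)
7 | lithium 2-[(2S,3R)-3-[(2R)-2-hydroxy-2-methylpent-4-en-1-yl]-3-methyloxiran-2-yl]acetate | [Li+].[O-]C(=O)C[C@@H]1O[C@]1(C)C[C@](C)(O)CC=C | intermediate (not isolated)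
8 | 2-[(2S,3R)-3-[(2R)-2-hydroxy-2-methylpent-4-en-1-yl]-3-methyloxiran-2-yl]acetic acid | OC(=O)C[C@@H]1O[C@]1(C)C[C@](C)(O)CC=C | intermediate (not isolated)
9 | (4S,5S)-4-hydroxy-5-[(2R)-2-hydroxy-2-methylpent-4-en-1-yl]-5-methyloxolan-2-one | C[C@@](O)(CC=C)C[C@]1(C)OC(=O)C[C@@H]1O | intermediate
10 | 1-(benzyloxy)-4-bromobenzene | Brc1ccc(OCc2ccccc2)cc1 | starting material
11 | 8-bromooct-1-ene | C=CCCCCCCBr | starting material
12 | [4-(benzyloxy)phenyl]magnesium bromide | Br[Mg]c1ccc(OCc2ccccc2)cc1 | intermediate (not isolated)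
13 | 1-(benzyloxy)-4-(oct-7-en-1-yl)benzene | C=CCCCCCCc1ccc(OCc2ccccc2)cc1 | intermediate
14 | (4S,5S)-5-[(2R,4E)-11-[4-(benzyloxy)phenyl]-2-hydroxy-2-methylundec-4-en-1-yl]-4-hydroxy-5-methyloxolan-2-one | C[C@@](O)(C/C=C/CCCCCCc1ccc(OCc2ccccc2)cc1)C[C@]1(C)OC(=O)C[C@@H]1O | intermediate
15 | (4S,5S)-4-hydroxy-5-[(2R)-2-hydroxy-11-(4-hydroxyphenyl)-2-methylundecyl]-5-methyloxolan-2-one | C[C@@](O)(CCCCCCCCCc1ccc(O)cc1)C[C@]1(C)OC(=O)C[C@@H]1O | target

## Step count and risks

Total step count: 8. Longest linear sequence: 7 (steps 1, 2, 3, 4, 5, 7, 8).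

**Step 4 (Baeyer–Villiger in the presence of two olefins).** The risks are competing epoxidation, migration of the allylic CH2, or acid-induced ionisation of the tertiary lactone. The fallback drops the ring expansion and builds the carbinol by carbonyl addition. It sets out from 3: selective ozonolysis of the tetrasubstituted silyl enol ether bond (O3, 1 equiv, CH2Cl2, −78 °C; Me2S) gives tert-butyldimethylsilyl (3Z)-4-methyl-6-oxohept-3-enoate F3. Catalytic enantioselective allylboration of its methyl ketone (2-allyl-1,3,2-dioxaborinane, 3,3′-dibromo-BINOL catalyst, t-BuOH, toluene, with the BINOL enantiomer chosen to give 6R) gives tert-butyldimethylsilyl (3Z,6R)-6-hydroxy-4,6-dimethylnona-3,8-dienoate F4. LiOH in THF/H2O cleaves the silyl ester, and the route is rejoined at 6.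

**Step 5 (telescoped saponification, Shi epoxidation of a Z-trisubstituted olefin as its carboxylate, and epoxide-opening lactonisation).** The risks are moderate face selectivity, olefin migration into conjugation during hydrolysis, and loss of stereospecificity at the tertiary carbon. The fallback moves to a neutral ester and to hydroxyl-directed metal catalysis. It sets out from 5: K2CO3/MeOH at 0 °C gives methyl (3Z,6R)-6-hydroxy-4,6-dimethylnona-3,8-dienoate F5. Epoxidation directed by the tertiary homoallylic hydroxyl (Hf(Ot-Bu)4, chiral bishydroxamic acid ligand, cumene hydroperoxide, toluene) gives methyl 2-[(2S,3R)-3-[(2R)-2-hydroxy-2-methylpent-4-en-1-yl]-3-methyloxiran-2-yl]acetate F6. Camphorsulfonic acid in wet CH2Cl2 closes the lactone with inversion at the tertiary carbon, and the route is rejoined at 9.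

**Step 3 (asymmetric allylation from a tert-butyldimethylsilyl dienol ether).** The risks are slow silyl transfer, enolate scrambling towards the conjugated dienolate, and erosion of ee. The fallback goes through an isolated enol carbonate and the inner-sphere decarboxylative manifold, with no fluoride and no free alkoxide. It sets out from 3: MeLi in THF at 0 °C gives lithium 2,4-dimethylcyclohexa-1,4-dien-1-olate F1. Trapping with allyl chloroformate at −78 °C gives allyl 2,4-dimethylcyclohexa-1,4-dien-1-yl carbonate F2. Pd2(dba)3/(S)-t-Bu-PHOX in THF at 25 °C effects decarboxylative allylation, and the route is rejoined at 4.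

## Further compounds

F1 | step 3 | lithium 2,4-dimethylcyclohexa-1,4-dien-1-olate | [Li+].[O-]C1=C(C)CC(C)=CC1
F2 | step 3 | allyl 2,4-dimethylcyclohexa-1,4-dien-1-yl carbonate | C=CCOC(=O)OC1=C(C)CC(C)=CC1
F3 | step 4 | tert-butyldimethylsilyl (3Z)-4-methyl-6-oxohept-3-enoate | CC(=O)C/C(C)=C\CC(=O)O[Si](C)(C)C(C)(C)C
F4 | step 4 | tert-butyldimethylsilyl (3Z,6R)-6-hydroxy-4,6-dimethylnona-3,8-dienoate | C=CC[C@@](C)(O)C/C(C)=C\CC(=O)O[Si](C)(C)C(C)(C)C
F5 | step 5 | methyl (3Z,6R)-6-hydroxy-4,6-dimethylnona-3,8-dienoate | COC(=O)C/C=C(C)\C[C@](C)(O)CC=C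
F6 | step 5 | methyl 2-[(2S,3R)-3-[(2R)-2-hydroxy-2-methylpent-4-en-1-yl]-3-methyloxiran-2-yl]acetate | COC(=O)C[C@@H]1O[C@]1(C)C[C@](C)(O)CC=C
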